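I set east beside south, its neighbour with the same charges at the same temperature, to see what it does to the homo dimer when the feed carries the nucleophile in one flask and the electrophile in the other.

    electrophile + nucleophile → acid + product + leaving group (k1 = 0.282 /M/s, Ea1 = 42.0 kJ/mol)
    protonated nucleophile ⇌ nucleophile + acid, settled at all times (K2 = 3.2 × 10⁻¹⁰ M, ΔH2 = −40.0 kJ/mol)
    buffer acid ⇌ buffer base + acid, settled at all times (K3 = 1.3 × 10⁻⁸ M, ΔH3 = −67.0 kJ/mol)
    2 electrophile → homo dimer (k4 = 0.0405 /M/s, Ea4 = 68.0 kJ/mol)
    nucleophile + leaving group ⇌ idle adduct, settled at all times (K5 = 13.3 /M, ΔH5 = −27.0 kJ/mol)
    scavenger + leaving group → scavenged by-product (k6 = 22.2 /M/s, Ea6 = 53.0 kJ/mol)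
    (constants at 20 °C)

the same everywhere: buffer base 0.297 M; buffer acid 9.90 mM; scavenger 0.0990 M; time 30 s

| run | electrophile | nucleophile | remark | temperature |
|---|---|---|---|---|
| south-west | 0.099 M | 0.0940 M (fed, over 20 s) | the addition at −10 °C, then warmed to 20 °C; the feed brings no volume worth counting |  |
| east | 0.099 M | 0.0940 M (fed, over 20 s) | all else is in the flask from the start; the feed brings no volume worth counting | 20 °C |
| south | 0.099 M (fed, over 20 s) | 0.0940 M | all else is in the flask from the start; the feed brings no volume worth counting | 20 °C |
| north-west | 0.099 M | 0.0940 M | everything together at the start at −10 °C, warmed to 20 °C at 20 s |  |

* the flask that comes out highest in amount of homo dimer, in percent of the electrophile charged; "all alike" if 1.5 percentage points covers them all (south-west / east / south / north-west / all alike)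
* amount of homo dimer at the end, in percent of the electrophile charged, south-west
* amount of homo dimer at the end, in percent of the electrophile charged, east
* amount of homo dimer at the end, in percent of the electrophile charged, south
* amount of homo dimer at the end, in percent of the electrophile charged, north-west

- acid is the free proton; pH is minus the decimal logarithm of its molar concentration
- percentages count the electrophile that a species holds: one homo dimer counts as two
- leaving group is meant together with its idle adduct
- a step written with two of one species runs at k times the square of its concentration and takes two of it each time
- at 20 °C the constants are as listed, elsewhere as the activation energies and enthalpies make them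

I reckoned with one clock, the dimer clock τ, the first half-life of the electrophile by dimerisation alone at its full charge:

τ = 125 s

Dimerisation is second-order in c(electrophile), so on a decimal logarithm each decade of concentration is two decades of rate. I therefore counted the time θ that the flask spends as if c(electrophile) stood at its full charge and the dimerisation constant at its value at 20 °C. The share of the electrophile lost to homo dimer is then θ/(θ + τ), which is the exact integral for a flask with dimerisation as its one consuming step.

In east the electrophile is present from the start, so θ is the whole 30 s. In south c(electrophile) climbs as a ramp during the feed, and the mean square of a ramp is a third of the square of its top. The cold flasks lose 1.38 decades of the dimerisation constant at −10 °C, a factor of 24.1, for the first 20 s.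

east: θ = 30 s, share 19.4%

south: θ = 16.7 s, share 11.8%

south-west and north-west: θ = 10.8 s, share 7.99%

The shares of east and south stand in a ratio of 1.64, against 1.80 for their θ values. That gap of 7.6 percentage points is wider than the margin of 1.5 points, so I committed to east as highest. I left the step to product out of this, and it consumes electrophile as well, so I held these figures as upper ones.

The forecast named east, with 6.5% for south-west, 16% for east, 8% for south and 6.1% for north-west, saying “feeding the electrophile (south) keeps its concentration low for most of the time”.

East came highest at 16.1%, against 8.00% for south, 6.46% for south-west and 6.15% for north-west, each below my figure. Over the first 20 s the mean c(electrophile) was 0.0871 M in east and 0.0424 M in south. East kept 82.8% of its clock figure. The neighbour of east charged with 0.059 M of electrophile has a clock of 209 s, longer than τ, so its share over 30 s is 12.5%, and with east's fraction 10.3%. That neighbour gave 10.1%.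

The numbers of this flask were set for the occasion; the result is computed.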